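**Plan**

1. Numbering (jatrophane): five-membered ring C15(OAc)–C1H=C2(Me)–C3(=O)–C4(=C5H); large ring C4=C5–C6(Me)(O)–C7–C8–C9(H)(O)–C10Me2–C11–C12–C13(Me)–C14(=O)–C15. Cuts, in order: C14=O / 15-OAc / C4=C5 (functional-group level), C4–C15 (aldol), C3=O + C15=O → one furan oxygen, C11–C12 (RCM), C3–C4 (furyl anion + epoxide), C13–C14 (crotylation), O–C6 (epoxide opening), C9–C10 (prenylation).
2. Enabling feature: C3=O and the C15 carbinol carbon stand 1,4 across the cis C1=C2 bond, and C15–O is β to C3=O through C4. The ring C15–C1–C2–C3–C4 is therefore the aldol retron of a cis-ene-1,4-dione, i.e. of an oxidised 2,5-disubstituted 3-methylfuran whose α-carbons are C3 and C15.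
3. Forward: trans-tetrahydrofuran first (O–C6), then a [10](2,5)furanophane by fragment union and RCM, then furan → Z-enedione with singlet oxygen, then the cyclopentenone as the last ring by transannular aldol; elimination, acetylation and oxidation finish.
4. Stereochemistry: C9 from Brown reverse prenylation; C6 from Sharpless epoxidation and invertive 5-exo opening; C13 and a temporary C14 centre from Brown anti-crotylation; C15 from 1,2-induction by C14 in the aldol; 4E from thermodynamic E1cB.
5. Helpers: furan ring (masked enedione), C14–OPMB (control element, avoids an acylfuran, later the ketone), O5–TES (later the leaving group); all are taken out in steps 12–17.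

Key step: step 13

Remarks on the chemistry:
- The bromofuran starting material of step 5 is taken as purchasable (otherwise one step from 3-methylfuran with NBS).
- The two allylboranes carry isopinocampheyl groups from (−)-α-pinene (lIpc) and are prepared beforehand as stock reagents.
- The C4 configuration of the aldol products, the bridgehead configuration of the endoperoxide and the E/Z geometry of the RCM olefin are left open in the SMILES, because each is erased in a later step.

**Route**

Step 1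
Reactants: 1 geranyl acetate
Product: 2 (2E)-3-methyl-6-oxohex-2-en-1-yl acetate
Conditions: O3 (1 equiv, Sudan III end point), CH2Cl2, −78 °C; then Me2S, −78 °C → rt
Reagents that add atoms: ozone, [O-][O+]=O
Why: Chemoselective ozonolysis should cleave the electron-rich remote 6,7-alkene in preference to the 2,3-alkene deactivated by the allylic acetate, and Me2S reduces the ozonide to the aldehyde.

Step 2
Reactants: 2 (2E)-3-methyl-6-oxohex-2-en-1-yl acetate
Product: 4 (2E,6S)-3,7,7-trimethylnona-2,8-diene-1,6-diol, via borinate 3 (not isolated)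
Conditions: (lIpc)2B–CH2CH=CMe2 [preformed from (+)-Ipc2BH and 3-methylbuta-1,2-diene], Et2O, −78 °C; then 3 M NaOH, 30% H2O2, MeOH, 0 °C → rt
Reagents that add atoms: B-(3-methylbut-2-en-1-yl)diisopinocampheylborane, CC(C)=CCB([C@H]1C[C@H]2C[C@@H]([C@@H]1C)C2(C)C)[C@H]1C[C@H]2C[C@@H]([C@@H]1C)C2(C)C
Why: Brown asymmetric reverse prenylation (γ-selective allylboration through a chair transition state) installs C10 with its two methyl groups and the vinyl group and should set C9 as S under control of the isopinocampheyl ligands, while the alkaline oxidative work-up cleaves the borinate and saponifies the acetate.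

Step 3
Reactants: 4 (2E,6S)-3,7,7-trimethylnona-2,8-diene-1,6-diol
Product: 6 (1R)-1-[(2S,5S)-2-methyl-5-(2-methylbut-3-en-2-yl)oxolan-2-yl]ethane-1,2-diol, via epoxy diol 5 (not isolated)
Conditions: Ti(Oi-Pr)4 (cat.), D-(−)-diethyl tartrate (cat.), t-BuOOH, 4 Å MS, CH2Cl2, −20 °C; then CSA (cat.), 0 °C → rt
Reagents that add atoms: tert-butyl hydroperoxide, CC(C)(C)OO
Why: Sharpless asymmetric epoxidation of the geraniol-type E-allylic alcohol (D-tartrate, 5R,6R epoxide) is followed by acid-catalysed 5-exo-tet opening at the tertiary epoxide carbon by the C9 hydroxyl, which inverts C6 and should give the 2,5-trans tetrahydrofuran (6S,9S) with a free C5 hydroxyl.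

Step 4
Reactants: 6 (1R)-1-[(2S,5S)-2-methyl-5-(2-methylbut-3-en-2-yl)oxolan-2-yl]ethane-1,2-diol
Product: 8 (2S,5S)-2-methyl-5-(2-methylbut-3-en-2-yl)-2-[(2R)-oxiran-2-yl]oxolane, via tosylate 7 (not isolated)
Conditions: NaH (2.2 equiv), 1-(p-toluenesulfonyl)imidazole, THF, 0 °C → rt
Reagents that add atoms: none
Why: One-pot terminal epoxide formation from a 1,2-diol: selective sulfonylation of the primary hydroxyl and intramolecular Williamson displacement by the secondary alkoxide, with retention at C5.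

Step 5
Reactants: 9 2-bromo-3-methylfuran
Product: 10 5-bromo-4-methylfuran-2-carbaldehyde
Conditions: LDA, THF, −78 °C; then DMF, −78 → 0 °C; H2O
Reagents that add atoms: N,N-dimethylformamide, CN(C)C=O
Why: Directed deprotonation at the only free α-position of the furan by the amide base (the bromine is kept) and formylation of the furyllithium with DMF.

Step 6
Reactants: 10 5-bromo-4-methylfuran-2-carbaldehyde
Product: 12 (1R,2R)-1-(5-bromo-4-methylfuran-2-yl)-2-methylbut-3-en-1-ol, via borinate 11 (not isolated)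
Conditions: (E)-crotyl-B(lIpc)2 [preformed from trans-2-butene, KOt-Bu/n-BuLi, (+)-Ipc2BOMe, BF3·OEt2], THF/Et2O, −78 °C; then 3 M NaOH, 30% H2O2, 0 °C → rt
Reagents that add atoms: B-[(E)-but-2-en-1-yl]diisopinocampheylborane, C/C=C/CB([C@H]1C[C@H]2C[C@@H]([C@@H]1C)C2(C)C)[C@H]1C[C@H]2C[C@@H]([C@@H]1C)C2(C)C
Why: Brown asymmetric crotylboration, in which the E-crotyl geometry gives the anti adduct through the chair transition state and the lIpc ligands select the aldehyde face, should set C13 (R, kept to the end) and the temporary C14 centre (R) together.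

Step 7
Reactants: 12 (1R,2R)-1-(5-bromo-4-methylfuran-2-yl)-2-methylbut-3-en-1-ol
Product: 13 2-bromo-5-[(1R,2R)-1-(4-methoxybenzyloxy)-2-methylbut-3-en-1-yl]-3-methylfuran
Conditions: NaH, PMBCl, n-Bu4NI (cat.), THF/DMF, 0 °C → rt
Reagents that add atoms: 4-methoxybenzyl chloride, COc1ccc(CCl)cc1
Why: Williamson etherification under basic conditions, chosen because the furfuryl alcohol would ionise under acidic benzylation, gives the non-participating ether that later steers the aldol.

Step 8
Reactants: 13 2-bromo-5-[(1R,2R)-1-(4-methoxybenzyloxy)-2-methylbut-3-en-1-yl]-3-methylfuran; 8 (2S,5S)-2-methyl-5-(2-methylbut-3-en-2-yl)-2-[(2R)-oxiran-2-yl]oxolane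
Product: 15 coupled furyl alcohol (5R,6S,9S,13R,14R), via furyllithium 14 (not isolated)
Conditions: 13 (1.3 equiv), n-BuLi, THF, −78 °C; then 8, BF3·OEt2, −78 °C
Reagents that add atoms: none
Why: Bromine–lithium exchange gives the 2-furyllithium regiospecifically next to the ring methyl group, and BF3-assisted SN2 opening of the terminal epoxide at its CH2 terminus forms the C3–C4 bond and leaves the C5 hydroxyl.

Step 9
Reactants: 15 coupled furyl alcohol
Product: 16 C5 triethylsilyl ether of 15
Conditions: Et3SiOTf, 2,6-lutidine, CH2Cl2, −78 °C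
Reagents that add atoms: triethylsilyl trifluoromethanesulfonate, CC[Si](CC)(CC)OS(=O)(=O)C(F)(F)F
Why: Silylation of the hindered secondary hydroxyl with a silyl triflate masks O5, which must not add to the enedione in steps 12–13 and later becomes the leaving group.

Step 10
Reactants: 16 C5 triethylsilyl ether
Product: 17 unsaturated [10](2,5)furanophane (C11=C12)
Conditions: Grubbs II (10 mol %), CH2Cl2 (1 mM), 40 °C
Reagents that add atoms: none
Why: Ring-closing olefin metathesis of the two monosubstituted vinyl groups at high dilution should close the 13-membered ring (counted through both ring oxygens) with loss of ethene, the olefin geometry being irrelevant.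

Step 11
Reactants: 17 unsaturated [10](2,5)furanophane
Product: 18 saturated [10](2,5)furanophane
Conditions: H2 (1 atm), [Ir(cod)(PCy3)(py)]PF6 (5 mol %), CH2Cl2, rt
Reagents that add atoms: none
Why: Homogeneous hydrogenation with Crabtree's catalyst should reduce the hindered disubstituted alkene while sparing the aromatic furan, the furfuryl PMB ether (no hydrogenolysis as with Pd) and the silyl ether.

Step 12
Reactants: 18 saturated [10](2,5)furanophane
Product: 20 macrocyclic (1Z)-ene-3,15-dione, via endoperoxide 19 (not isolated)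
Conditions: O2, tetraphenylporphyrin (cat.), visible light, CH2Cl2, −78 °C; then Me2S, −78 → 0 °C
Reagents that add atoms: dioxygen, O=O
Why: [4+2] photooxygenation of the trisubstituted furan with singlet oxygen gives the strained 2,5-endoperoxide, whose reduction with Me2S unmasks the ene-1,4-dione with the cis geometry inherited from the furan.

Step 13
Reactants: 20 macrocyclic (1Z)-ene-3,15-dione
Product: 21 (5R,6S,9S,13R,14R,15S)-15-hydroxy-14-(4-methoxybenzyloxy)-5-(triethylsilyloxy)-6,9-epoxyjatroph-1-en-3-one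
Conditions: DBU (1.5 equiv), CH2Cl2, 0 °C → rt
Reagents that add atoms: none
Why: DBU enolises the C3 ketone toward C4 and the enolate adds across the ring to the C15 ketone, which the cis C1=C2 bond of the furan-derived enedione holds 1,4 to C3, so that the C4–C15 bond closes the cyclopentenone C15–C1–C2–C3–C4 and contracts the 14-membered oxa-bridged ring to the 12-membered carbocycle in one event. The closest known reaction type is the base-mediated transannular aldol addition of macrocyclic cis-ene-1,4-diones, obtained by oxidative opening of 2,5-bridged furans, to ring-fused 4-hydroxycyclopent-2-enones. The five-membered ring closes in the 5-(enolexo)-exo-trig mode. The new C15 carbinol centre is controlled by the temporary C14 centre in a polar Felkin–Anh arrangement, in which the C14–OPMB bond lies anti to the incoming C4 and points out of the ring while the C13 chain sits inside, so that the (14R) ether should give (15S); the C4 centre formed with it needs no control because it becomes sp2 in step 15. The step needs enolisation at C4 and not at C14, and C–C instead of C–O bond formation, which is secured by the tertiary, hindered, ether-flanked C14–H, by the TES ether on O5 (no oxa-Michael addition to C1) and by the metal-free amidine base (no chelate that would reverse the Felkin sense). The addition is reversible under these conditions, so the more stable ring-fused aldol should accumulate before it is locked in step 15.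

Step 14
Reactants: 21 aldol product
Product: 22 (5R,6S,9S,13R,14R,15S)-5,15-dihydroxy-14-(4-methoxybenzyloxy)-6,9-epoxyjatroph-1-en-3-one
Conditions: HF·pyridine, pyridine, THF, 0 °C
Reagents that add atoms: none
Why: Buffered fluoride-mediated desilylation should cleave the secondary triethylsilyl ether without touching the PMB ether, the tertiary carbinol or the enone.

Step 15
Reactants: 22 5,15-diol
Product: 24 (4E,6S,9S,13R,14R,15S)-15-acetoxy-14-(4-methoxybenzyloxy)-6,9-epoxyjatropha-1,4-dien-3-one, via diacetate 23 (not isolated)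
Conditions: Ac2O (excess), DMAP, Et3N, CH2Cl2, rt → 40 °C; then DBU, 0 °C → rt
Reagents that add atoms: acetic anhydride, CC(=O)OC(C)=O
Why: DMAP-catalysed acetylation of both hydroxyls followed by E1cB loss of the C5 acetate through the C3 enolate should give the exocyclic C4=C5 bond as the thermodynamically favoured E isomer (C6 anti to the C3 carbonyl, the geometry that keeps a cis olefin in the 12-membered ring), while the C15 acetate stays because its loss would give a cyclopentadienone.

Step 16
Reactants: 24 15-acetoxy-14-PMB ether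
Product: 25 (4E,6S,9S,13R,14R,15S)-15-acetoxy-14-hydroxy-6,9-epoxyjatropha-1,4-dien-3-one
Conditions: DDQ, CH2Cl2/pH 7 buffer (10:1), 0 °C
Reagents that add atoms: none
Why: Oxidative cleavage of the p-methoxybenzyl ether (hydride abstraction, then hydrolysis of the oxocarbenium ion) under neutral conditions should leave the tertiary allylic acetate and the cross-conjugated dienone untouched.

Step 17
Reactants: 25 15-acetoxy-14-alcohol
Product: 26 (4E,6S,9S,13R,15S)-15-acetoxy-6,9-epoxyjatropha-1,4-diene-3,14-dione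
Conditions: Dess–Martin periodinane, NaHCO3, CH2Cl2, 0 °C → rt
Reagents that add atoms: none
Why: Dess–Martin oxidation of the secondary alcohol under buffered, non-basic conditions should give the C14 ketone without epimerising the adjacent C13 centre.

**Compound list**

1 | geranyl acetate, (2E)-3,7-dimethylocta-2,6-dien-1-yl acetate | CC(=O)OC/C=C(\C)CCC=C(C)C | starting material
2 | (2E)-3-methyl-6-oxohex-2-en-1-yl acetate | CC(=O)OC/C=C(\C)CCC=O | intermediate
3 | (2E,6S)-6-[bis(isopinocampheyl)boranyloxy]-3,7,7-trimethylnona-2,8-dien-1-yl acetate | CC(=O)OC/C=C(\C)CC[C@H](OB([C@H]1C[C@H]2C[C@@H]([C@@H]1C)C2(C)C)[C@H]1C[C@H]2C[C@@H]([C@@H]1C)C2(C)C)C(C)(C)C=C | intermediate (not isolated)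
4 | (2E,6S)-3,7,7-trimethylnona-2,8-diene-1,6-diol | OC/C=C(\C)CC[C@H](O)C(C)(C)C=C | intermediate
5 | (3S)-1-[(2R,3R)-3-(hydroxymethyl)-2-methyloxiran-2-yl]-4,4-dimethylhex-5-en-3-ol | OC[C@H]1O[C@]1(C)CC[C@H](O)C(C)(C)C=C | intermediate (not isolated)
6 | (1R)-1-[(2S,5S)-2-methyl-5-(2-methylbut-3-en-2-yl)oxolan-2-yl]ethane-1,2-diol | OC[C@@H](O)[C@]1(C)CC[C@H](O1)C(C)(C)C=C | intermediate
7 | (2R)-2-hydroxy-2-[(2S,5S)-2-methyl-5-(2-methylbut-3-en-2-yl)oxolan-2-yl]ethyl 4-methylbenzenesulfonate | Cc1ccc(cc1)S(=O)(=O)OC[C@@H](O)[C@]1(C)CC[C@H](O1)C(C)(C)C=C | intermediate (not isolated)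
8 | (2S,5S)-2-methyl-5-(2-methylbut-3-en-2-yl)-2-[(2R)-oxiran-2-yl]oxolane | C1O[C@H]1[C@]2(C)CC[C@H](O2)C(C)(C)C=C | intermediate
9 | 2-bromo-3-methylfuran | Cc1ccoc1Br | starting material
10 | 5-bromo-4-methylfuran-2-carbaldehyde | O=Cc1cc(C)c(Br)o1 | intermediate
11 | O-[bis(isopinocampheyl)boranyl] derivative of 12 | C=C[C@@H](C)[C@@H](OB([C@H]1C[C@H]2C[C@@H]([C@@H]1C)C2(C)C)[C@H]1C[C@H]2C[C@@H]([C@@H]1C)C2(C)C)c1cc(C)c(Br)o1 | intermediate (not isolated)
12 | (1R,2R)-1-(5-bromo-4-methylfuran-2-yl)-2-methylbut-3-en-1-ol | C=C[C@@H](C)[C@@H](O)c1cc(C)c(Br)o1 | intermediate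
13 | 2-bromo-5-[(1R,2R)-1-(4-methoxybenzyloxy)-2-methylbut-3-en-1-yl]-3-methylfuran | C=C[C@@H](C)[C@@H](OCc1ccc(OC)cc1)c1cc(C)c(Br)o1 | intermediate
14 | 5-[(1R,2R)-1-(4-methoxybenzyloxy)-2-methylbut-3-en-1-yl]-3-methylfuran-2-yllithium | C=C[C@@H](C)[C@@H](OCc1ccc(OC)cc1)c1cc(C)c([Li])o1 | intermediate (not isolated)
15 | (1R)-2-{5-[(1R,2R)-1-(4-methoxybenzyloxy)-2-methylbut-3-en-1-yl]-3-methylfuran-2-yl}-1-[(2S,5S)-2-methyl-5-(2-methylbut-3-en-2-yl)oxolan-2-yl]ethan-1-ol | C=C[C@@H](C)[C@@H](OCc1ccc(OC)cc1)c1cc(C)c(o1)C[C@@H](O)[C@]2(C)CC[C@H](O2)C(C)(C)C=C | intermediate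
16 | triethylsilyl ether of 15 at O5 | C=C[C@@H](C)[C@@H](OCc1ccc(OC)cc1)c1cc(C)c(o1)C[C@@H](O[Si](CC)(CC)CC)[C@]2(C)CC[C@H](O2)C(C)(C)C=C | intermediate
17 | (5R,6S,9S,13R,14R)-3,15:6,9-diepoxy-14-(4-methoxybenzyloxy)-5-(triethylsilyloxy)-4,15-secojatropha-1(15),2,11-triene (E/Z at C11=C12 open) | C3[C@@H](C)[C@@H](OCc1ccc(OC)cc1)c1cc(C)c(o1)C[C@@H](O[Si](CC)(CC)CC)[C@]2(C)CC[C@H](O2)C(C)(C)C=3 | intermediate
18 | (5R,6S,9S,13R,14R)-3,15:6,9-diepoxy-14-(4-methoxybenzyloxy)-5-(triethylsilyloxy)-4,15-secojatropha-1(15),2-diene | C3[C@@H](C)[C@@H](OCc1ccc(OC)cc1)c1cc(C)c(o1)C[C@@H](O[Si](CC)(CC)CC)[C@]2(C)CC[C@H](O2)C(C)(C)C3 | intermediate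
19 | 3,15-endoperoxide of 18 (furan C3 and C15 bridged by O–O) | C3[C@@H](C)[C@@H](OCc1ccc(OC)cc1)C45C=C(C)C(O4)(OO5)C[C@@H](O[Si](CC)(CC)CC)[C@]2(C)CC[C@H](O2)C(C)(C)C3 | intermediate (not isolated)
20 | (1Z,5R,6S,9S,13R,14R)-14-(4-methoxybenzyloxy)-5-(triethylsilyloxy)-6,9-epoxy-4,15-secojatroph-1-ene-3,15-dione | C3[C@@H](C)[C@@H](OCc1ccc(OC)cc1)C(=O)/C=C(C)\C(=O)C[C@@H](O[Si](CC)(CC)CC)[C@]2(C)CC[C@H](O2)C(C)(C)C3 | intermediate
21 | (5R,6S,9S,13R,14R,15S)-15-hydroxy-14-(4-methoxybenzyloxy)-5-(triethylsilyloxy)-6,9-epoxyjatroph-1-en-3-one (C4 open) | O[C@@]12C=C(C)C(=O)C1[C@@H](O[Si](CC)(CC)CC)[C@]3(C)CC[C@H](O3)C(C)(C)CC[C@@H](C)[C@H]2OCc1ccc(OC)cc1 | intermediate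
22 | (5R,6S,9S,13R,14R,15S)-5,15-dihydroxy-14-(4-methoxybenzyloxy)-6,9-epoxyjatroph-1-en-3-one (C4 open) | O[C@@]12C=C(C)C(=O)C1[C@@H](O)[C@]3(C)CC[C@H](O3)C(C)(C)CC[C@@H](C)[C@H]2OCc1ccc(OC)cc1 | intermediate
23 | 5,15-di-O-acetate of 22 | CC(=O)O[C@@]12C=C(C)C(=O)C1[C@@H](OC(C)=O)[C@]3(C)CC[C@H](O3)C(C)(C)CC[C@@H](C)[C@H]2OCc1ccc(OC)cc1 | intermediate (not isolated)
24 | (4E,6S,9S,13R,14R,15S)-15-acetoxy-14-(4-methoxybenzyloxy)-6,9-epoxyjatropha-1,4-dien-3-one | CC(=O)O[C@@]12C=C(C)C(=O)/C1=C/[C@]3(C)CC[C@H](O3)C(C)(C)CC[C@@H](C)[C@H]2OCc1ccc(OC)cc1 | intermediate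
25 | (4E,6S,9S,13R,14R,15S)-15-acetoxy-14-hydroxy-6,9-epoxyjatropha-1,4-dien-3-one | CC(=O)O[C@@]12C=C(C)C(=O)/C1=C/[C@]3(C)CC[C@H](O3)C(C)(C)CC[C@@H](C)[C@H]2O | intermediate
26 | (4E,6S,9S,13R,15S)-15-acetoxy-6,9-epoxyjatropha-1,4-diene-3,14-dione (CNP0144863.1) | CC(=O)O[C@@]12C=C(C)C(=O)/C1=C/[C@]1(C)CC[C@H](O1)C(C)(C)CC[C@@H](C)C2=O | target

**Count and risks**

Total steps: 17. Longest linear sequence: 14 (steps 1–4, then 8–17).

Steps most likely to fail:

Step 13 (transannular aldol). The ring may force a reacting conformation in which C4 reaches the other face of the C15 carbonyl, or enolisation may drift toward C14 and erode the temporary centre, so that the C15 carbinol forms with poor or reversed facial selectivity. The fallback sets out from 20 and comes back at 26; it removes the C14 centre before ring closure. DDQ in CH2Cl2/pH 7 buffer would free the α-hydroxy enedione F1, and Dess–Martin oxidation would give the ene-trione F2, whose C15 carbonyl is flanked by an sp2, non-enolisable C14 and is more electrophilic. Et3N or DBU would then close the ring reversibly, under thermodynamic control by C13 and the oxa-bridge, to the 15-hydroxy-3,14-dione F3. HF·pyridine would give the 5,15-diol F4, and Ac2O/DMAP/Et3N followed by DBU would convert it through the diacetate F5 into 26.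

Step 10 (ring-closing metathesis). Both olefins are hindered (one neopentylic, one next to the C13 branch) and the product is a trans-bridged furanophane, so initiation may be slow and oligomerisation may outrun ring closure. The fallback sets out from 16 and comes back at 21; it opens the furan first, so that metathesis acts on a flexible chain. Photooxygenation of 16 (terminal vinyl groups do not react with singlet oxygen) and Me2S reduction would give, through the endoperoxide F6, the open-chain Z-enedione F7. Ring-closing metathesis at high dilution would give the 14-membered enedione F8, and the DBU aldol would give the cyclopentenone F9 that still carries the C11=C12 bond. Hydrogenation with Wilkinson's catalyst, which spares the conjugated trisubstituted enone, would return 21.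

Step 15 (double acetylation and elimination). The tertiary C15 carbinol beside the C14 ether may acylate sluggishly, the β-hydroxy ketone may suffer retro-aldol cleavage under base before the C4=C5 bond locks it, and the later release of O14 beside the acetate invites acyl migration. The fallback sets out from 22 and comes back at 26; it dehydrates first and acetylates last. MsCl/Et3N and then DBU would give, through the C5 mesylate F10, the dienone carbinol F11, in which retro-aldol is no longer possible. DDQ would give the 14,15-diol F12, and Parikh–Doering oxidation (SO3·pyridine, DMSO, i-Pr2NEt) would give the α-ketol F13. Acetylation of this less encumbered tertiary α-ketol (Ac2O, DMAP) would give 26.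

Further compounds
F1 | step 13 | (1Z,5R,6S,9S,13R,14R)-14-hydroxy-5-(triethylsilyloxy)-6,9-epoxy-4,15-secojatroph-1-ene-3,15-dione | C3[C@@H](C)[C@@H](O)C(=O)/C=C(C)\C(=O)C[C@@H](O[Si](CC)(CC)CC)[C@]2(C)CC[C@H](O2)C(C)(C)C3
F2 | step 13 | (1Z,5R,6S,9S,13R)-5-(triethylsilyloxy)-6,9-epoxy-4,15-secojatroph-1-ene-3,14,15-trione | C3[C@@H](C)C(=O)C(=O)/C=C(C)\C(=O)C[C@@H](O[Si](CC)(CC)CC)[C@]2(C)CC[C@H](O2)C(C)(C)C3
F3 | step 13 | (5R,6S,9S,13R,15S)-15-hydroxy-5-(triethylsilyloxy)-6,9-epoxyjatroph-1-ene-3,14-dione (C4 open) | O[C@@]12C=C(C)C(=O)C1[C@@H](O[Si](CC)(CC)CC)[C@]3(C)CC[C@H](O3)C(C)(C)CC[C@@H](C)C2=O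
F4 | step 13 | (5R,6S,9S,13R,15S)-5,15-dihydroxy-6,9-epoxyjatroph-1-ene-3,14-dione (C4 open) | O[C@@]12C=C(C)C(=O)C1[C@@H](O)[C@]3(C)CC[C@H](O3)C(C)(C)CC[C@@H](C)C2=O
F5 | step 13 | 5,15-di-O-acetate of F4 | CC(=O)O[C@@]12C=C(C)C(=O)C1[C@@H](OC(C)=O)[C@]3(C)CC[C@H](O3)C(C)(C)CC[C@@H](C)C2=O
F6 | step 10 | 2,5-endoperoxide of the furan of 16 | C=C[C@@H](C)[C@@H](OCc1ccc(OC)cc1)C45C=C(C)C(O4)(OO5)C[C@@H](O[Si](CC)(CC)CC)[C@]2(C)CC[C@H](O2)C(C)(C)C=C
F7 | step 10 | open-chain Z-enedione from 16 (two terminal vinyl groups kept) | C=C[C@@H](C)[C@@H](OCc1ccc(OC)cc1)C(=O)/C=C(C)\C(=O)C[C@@H](O[Si](CC)(CC)CC)[C@]2(C)CC[C@H](O2)C(C)(C)C=C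
F8 | step 10 | 11,12-didehydro derivative of 20 | C3[C@@H](C)[C@@H](OCc1ccc(OC)cc1)C(=O)/C=C(C)\C(=O)C[C@@H](O[Si](CC)(CC)CC)[C@]2(C)CC[C@H](O2)C(C)(C)C=3
F9 | step 10 | 11,12-didehydro derivative of 21 | O[C@@]12C=C(C)C(=O)C1[C@@H](O[Si](CC)(CC)CC)[C@]3(C)CC[C@H](O3)C(C)(C)C=C[C@@H](C)[C@H]2OCc1ccc(OC)cc1
F10 | step 15 | 5-O-methanesulfonate of 22 | O[C@@]12C=C(C)C(=O)C1[C@@H](OS(C)(=O)=O)[C@]3(C)CC[C@H](O3)C(C)(C)CC[C@@H](C)[C@H]2OCc1ccc(OC)cc1
F11 | step 15 | (4E,6S,9S,13R,14R,15S)-15-hydroxy-14-(4-methoxybenzyloxy)-6,9-epoxyjatropha-1,4-dien-3-one | O[C@@]12C=C(C)C(=O)/C1=C/[C@]3(C)CC[C@H](O3)C(C)(C)CC[C@@H](C)[C@H]2OCc1ccc(OC)cc1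
F12 | step 15 | (4E,6S,9S,13R,14R,15S)-14,15-dihydroxy-6,9-epoxyjatropha-1,4-dien-3-one | O[C@@]12C=C(C)C(=O)/C1=C/[C@]3(C)CC[C@H](O3)C(C)(C)CC[C@@H](C)[C@H]2O
F13 | step 15 | (4E,6S,9S,13R,15S)-15-hydroxy-6,9-epoxyjatropha-1,4-diene-3,14-dione | O[C@@]12C=C(C)C(=O)/C1=C/[C@]3(C)CC[C@H](O3)C(C)(C)CC[C@@H](C)C2=O
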